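## Structural features

The target is a 4→8 linked biflavanoid: an upper 4',7-dihydroxyflavan-3-ol (aromatic ring A, pyran ring C, 4-hydroxyphenyl ring B) whose C4 is bonded to C8 of the phloroglucinol ring D of a lower (−)-epicatechin unit (pyran ring F, catechol ring E). The upper unit has three contiguous stereocentres, C2, C3 and C4, all R: ring B and the 3-hydroxyl are cis, and the lower unit at C4 is trans to the 3-hydroxyl. The lower unit adds the cis pair C2/C3 (2R,3R) of epicatechin. C4 is a doubly benzylic methine between two electron-rich arenes, so the C4–C8 bond is open to acid cleavage, the C2–O1 bonds can ionise, and the free phenols oxidise in base; all hydroxyls therefore stay benzylated until the last step and strong acid is avoided. The real difficulty is twofold: to attach ring A to the configured C4 with its oxygen pattern fixed, and to close ring C in the 2,3-cis arrangement, which cationic closures do not give. Ring A is a resorcinol in which C4a bears C4, the neighbouring C8a bears O1, C7 bears a hydroxyl meta to O1, and C5, C6 and C8 are unsubstituted. That is the pattern a vinylketene and an alkoxyalkyne produce, so ring A can be grown onto C4 from a four-carbon unsaturated diazoketone arm (C4a, C5, C6, C8a) and a two-carbon ynol ether (C7, C8), emerging with a free C8a hydroxyl ready to close O1–C2.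

## Logic of the disconnections

**35 from 34.** The eight O–benzyl bonds are cut last. Benzyl is the only permanent protecting group, so one neutral hydrogenolysis frees every hydroxyl and the unprotected biflavanoid never meets acid or base. The demand is that nothing upstream carries a group hydrogenolysis cannot remove.

**34 from 33, and 33 from 32.** The O1–C2 bond of ring C is cut. Closing it by displacement with the ring A phenol lets C2 be set beforehand in an open chain with the opposite configuration and inverted in the closure. The gain is acyclic, chelation-controlled access to C2. The demand is an SN2 event at a carbon that could ionise, and a silyl ether on C2 (removed in going from 32 to 33) that survives until then.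

**32 from 22 and 27.** Ring A is taken apart along C8–C8a, C6–C7 and C4a–C8a. A whole aromatic ring disappears in one operation; the upper unit becomes an open chain carrying C2, C3, C4 and an unsaturated diazoketone, and two ring carbons plus the C7 oxygen come from 27. The forward step needs an E alkene, one orientation of cycloaddition, and conditions that leave C3 and C4 alone. Two design changes are built in. The benzyl ynol ether is consumed at or below room temperature and its excess removed before heating, because benzyl alkynyl ethers rearrange sigmatropically on warming. Light of 365 nm is used so the benzylated arenes are not excited.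

**27 from 23 and 24.** The O–C(sp) bond and the two chlorine-bearing carbons are traced to an alcohol and a chlorinated alkene. This is a one-flask preparation of a reagent that must be made fresh.

**22 from 20, and 20 from 18 and 19.** The diazo group is cut back to a methyl ketone, then the C4a=C5 double bond is cut by metathesis logic. Acylating diazomethane with a conjugated acid chloride is avoided because diazomethane would add across the double bond; a methyl enone and a deacylative diazo transfer reach the same diazoketone. The demands are enolisation at the methyl group only and metathesis at a hindered propenyl group.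

**18 from 17, 17 from 16, 16 from 13 and 14 (through 15), 13 from 12.** The silyl group, the C2–H bond, the C2–aryl bond and the amide are removed in turn. Ring B arrives as an aryl nucleophile and C2 as a ketone, so its configuration is set by hydride delivery under chelation with the C3 benzyloxy group. The demand is high anti selectivity, since this centre becomes C2 after inversion.

**12 from 9, and 9 from 7 and 8.** The C3–C4 bond is cut by a [3,3] shift of an allylic glycolate. Both upper-unit centres C3 and C4 then derive from one carbinol centre and two defined double-bond geometries, and the propenyl group that will become C4a=C5 appears with E geometry. The demand is a chelated Z enolate and a chair transition state.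

**7 from 6, and 6 from 4 and 5.** The C8–C(sp) bond of ring D is cut. The carbinol centre comes from the chiral pool with 5 and needs no asymmetric reaction on a substrate that already has stereocentres. The demands are a coupling at a hindered, electron-rich aryl bromide and a trans-selective alkyne reduction.

**4 from 3, 3 from 2, 2 from 1.** The C8–Br bond and five O–benzyl bonds are cut, leaving the natural flavanol that supplies rings D, E, F and both lower stereocentres. The demand is bromination at C8 and not C6.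

## Other disconnections considered

**Alternative 1:** The cut is C8–C8a of ring D, folding the phloroglucinol ring of the lower unit from a pyrone. Methoxide would open the 4-benzyloxy-2-pyrone A1, which carries the finished upper unit on a methylene group and a cinnamyl chain, to a keto ester. Its methylene carbanion would attack the ester carbon and aromatise to the ring D resorcinol A2.
- In its favour: the interflavan bond is at C8 by construction and cannot be at C6. The step is a plain base-mediated condensation with no photochemistry and no labile ynol ether. On operational simplicity of the key step it is the better plan.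
- Against it here: A2 still lacks ring F and both lower stereocentres. These would have to be made from the cinnamyl group by asymmetric dihydroxylation and a second cis-selective pyran closure, on a dimer-sized substrate with two free phenols. The natural flavanol that supplies these for nothing is discarded. A1 also needs a complete, correctly configured upper unit before the key step.
- Comparison: structurally it builds the aromatic ring that can be bought and leaves ring A and ring C of the upper unit as a separate, unsolved problem. Mechanistically it is enolate chemistry against a pericyclic cascade. Both spare the C4 centre, but the chosen plan does so under neutral conditions. In step count it is clearly longer.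

**Alternative 2:** The cut is C4–C4a. A Lewis acid would ionise the C4 acetate of the open-chain diacetate A3; the C3 acetate would bridge the cation as a dioxolanylium ion, and the 3-benzyloxyphenyl ether on C2 would attack C4 through its ortho carbon to give the 3-O-acetyl biflavanoid A4.
- In its favour: ring A is bought as a resorcinol monoether and not synthesised. The bridging acetate should deliver the 3,4-trans relationship whatever the C4 configuration of A3, so the step is stereoconvergent. In step count, and in setting C4 during ring closure, it is equal or better.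
- Against it here: the conditions that ionise C4 can also ionise the benzylic aryl ether at C2, which would lose the aryloxy group or scramble C2. They can also reverse the bond between C4 and ring D. The arene can attack through either carbon ortho to the ether oxygen. A3 needs an intermolecular, invertive etherification at the ionisable C2, which is harder than the intramolecular closure of the chosen plan. An extra deacetylation follows.
- Comparison: the alternative is shorter but places three acid-sensitive sites under a Lewis acid. The chosen plan is longer but forms ring A without any cationic intermediate.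

**Alternative 3:** The cut is O1–C2, the same bond as step 17, but from the cis-epoxide A5. Fluoride would free the ring A phenol and mild acid would let it open the epoxide at the benzylic carbon with inversion, giving A6 with a free 3-hydroxyl.
- In its favour: the closure is redox-neutral and produces no phosphine oxide or hydrazine waste, and the 3-hydroxyl needs no protecting group. On atom economy it is better, and on step count for the closure it is equal.
- Against it here: acid opening of an epoxide at a 4-benzyloxybenzylic carbon is borderline SN1, so inversion may erode. Attack at C3 to a five-membered ring and rearrangement of the epoxide to a ketone compete. The cis-epoxide must come from a face-selective epoxidation next to C4, which sets C2 and C3 together. The chosen plan sets C3 with C4 in one sigmatropic step and C2 by chelation control.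
- Comparison: it does not say how ring A reaches C4, so it is an end-game variant and not a replacement for the benzannulation. Both closures carry the same ionisation risk at C2.

Key step: step 15

Remark on the chemistry: the upper unit is read as (2R,3R,4R), that is 2,3-cis-3,4-trans. The benzannulation precursor 22 and product 32 carry the target's configuration at C3 and C4 and the opposite one at C2, as an invertive closure requires, so no stereodescriptor needed correction.

Abbreviations in names: EC8 = (2R,3R)-3,5,7-tris(benzyloxy)-2-[3,4-bis(benzyloxy)phenyl]chroman-8-yl (perbenzylated epicatechin bonded through C8); TBS = tert-butyldimethylsilyl.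

## Route

Step 1
Reactants: 1 (−)-epicatechin
Product: 2 5,7,3',4'-tetra-O-benzyl-(−)-epicatechin
Conditions: BnBr, K2CO3, DMF, 0 °C → rt, under argon
Reagents that add atoms: benzyl bromide, BrCc1ccccc1
Why: Williamson benzylation of the four phenols with a weak base; the aliphatic 3-hydroxyl is not deprotonated and C2 should not epimerise.

Step 2
Reactants: 2 5,7,3',4'-tetra-O-benzyl-(−)-epicatechin
Product: 3 3,5,7,3',4'-penta-O-benzyl-(−)-epicatechin
Conditions: NaH, BnBr, Bu4NI (cat.), THF/DMF, 0 °C → rt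
Reagents that add atoms: benzyl bromide, BrCc1ccccc1
Why: Williamson benzylation of the remaining secondary hydroxyl after deprotonation with NaH; no phenol is free, so ring opening at C2 is not possible.

Step 3
Reactants: 3 3,5,7,3',4'-penta-O-benzyl-(−)-epicatechin
Product: 4 8-bromo-3,5,7,3',4'-penta-O-benzyl-(−)-epicatechin
Conditions: NBS (1.0 equiv), CH2Cl2, −78 °C → rt
Reagents that add atoms: N-bromosuccinimide, O=C1CCC(=O)N1Br
Why: Electrophilic aromatic bromination of ring D; in 5,7-dialkoxyflavans C8 is the more reactive free position, and one equivalent at low temperature should keep the reaction there.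

Step 4
Reactants: 4 8-bromo-3,5,7,3',4'-penta-O-benzyl-(−)-epicatechin; 5 (R)-but-3-yn-2-ol
Product: 6 (R)-4-(EC8)but-3-yn-2-ol
Conditions: PdCl2(MeCN)2 (cat.), XPhos, Cs2CO3, MeCN/1,4-dioxane, 80 °C
Reagents that add atoms: none
Why: Copper-free Sonogashira coupling; the bulky electron-rich biarylphosphine lets zerovalent palladium insert into the hindered, electron-rich C8–Br bond, and the carbinol centre from 5 is not involved.

Step 5
Reactants: 6 (R)-4-(EC8)but-3-yn-2-ol
Product: 7 (R,E)-4-(EC8)but-3-en-2-ol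
Conditions: NaAlH2(OCH2CH2OMe)2 (Red-Al), THF, 0 °C → rt; aqueous Rochelle salt
Reagents that add atoms: none
Why: Hydroxyl-directed trans-hydroalumination of the propargylic alcohol followed by protonolysis gives the E allylic alcohol; the carbinol centre and the benzyl ethers are untouched.

Step 6
Reactants: 7 (R,E)-4-(EC8)but-3-en-2-ol; 8 2-(benzyloxy)acetic acid
Product: 9 (R,E)-4-(EC8)but-3-en-2-yl 2-(benzyloxy)acetate
Conditions: DCC, DMAP (cat.), CH2Cl2, 0 °C → rt; chromatography on Et3N-deactivated silica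
Reagents that add atoms: none
Why: Steglich esterification under non-acidic conditions, chosen because this electron-rich cinnamyl-type alcohol would ionise under acid.

Step 7
Reactants: 9 (R,E)-4-(EC8)but-3-en-2-yl 2-(benzyloxy)acetate
Product: 12 (2R,3R,E)-2-(benzyloxy)-3-(EC8)hex-4-enoic acid, via silyl ketene acetal 10 (not isolated), via trimethylsilyl ester 11 (not isolated)
Conditions: LiN(SiMe3)2, Me3SiCl/Et3N, THF, −78 °C → 20 °C; then dilute aqueous citric acid
Reagents that add atoms: none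
Why: Ireland–Claisen rearrangement of a glycolate: lithium chelation between the enolate oxygen and the benzyloxy group gives the Z ketene acetal 10, which rearranges through a chair with the carbinol methyl group equatorial. The E alkene and Z ketene acetal give the 2,3-syn pair (C3 and C4 of the upper unit, trans in ring C later), and the R carbinol centre is transferred to 2R,3R with a new E propenyl group.

Step 8
Reactants: 12 (2R,3R,E)-2-(benzyloxy)-3-(EC8)hex-4-enoic acid
Product: 13 (2R,3R,E)-2-(benzyloxy)-N-methoxy-N-methyl-3-(EC8)hex-4-enamide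
Conditions: MeNH(OMe)·HCl, EDC·HCl, HOBt, N-methylmorpholine, CH2Cl2, 0 °C → rt
Reagents that add atoms: N,O-dimethylhydroxylamine hydrochloride, CNOC.Cl
Why: Carbodiimide amidation to the Weinreb amide through the benzotriazolyl ester, conditions under which an α-alkoxy acid should not epimerise.

Step 9
Reactants: 13 (2R,3R,E)-2-(benzyloxy)-N-methoxy-N-methyl-3-(EC8)hex-4-enamide; 14 1-(benzyloxy)-4-bromobenzene
Product: 16 (2R,3R,E)-2-(benzyloxy)-1-[4-(benzyloxy)phenyl]-3-(EC8)hex-4-en-1-one, via Grignard reagent 15 (not isolated)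
Conditions: 14, Mg, THF, 50 °C; then 13, THF, 0 °C; cold 1 M HCl
Reagents that add atoms: none
Why: Aryl Grignard addition to a Weinreb amide; the chelated tetrahedral magnesium adduct persists until work-up, so the ketone is released only then and is not attacked twice.

Step 10
Reactants: 16 (2R,3R,E)-2-(benzyloxy)-1-[4-(benzyloxy)phenyl]-3-(EC8)hex-4-en-1-one
Product: 17 (1S,2R,3R,E)-2-(benzyloxy)-1-[4-(benzyloxy)phenyl]-3-(EC8)hex-4-en-1-ol
Conditions: Zn(BH4)2, Et2O, −20 °C
Reagents that add atoms: none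
Why: Chelation-controlled (Cram chelate) reduction: zinc bridges the ketone and the α-benzyloxy oxygen and hydride enters from the side of the C–H bond of the α-carbon, giving the 1,2-anti alcohol (1S). This is the C2 epimer that the invertive ring closure needs.

Step 11
Reactants: 17 (1S,2R,3R,E)-2-(benzyloxy)-1-[4-(benzyloxy)phenyl]-3-(EC8)hex-4-en-1-ol
Product: 18 TBS ether of 17: tert-butyl{[(1S,2R,3R,E)-2-(benzyloxy)-1-[4-(benzyloxy)phenyl]-3-(EC8)hex-4-en-1-yl]oxy}dimethylsilane
Conditions: TBSOTf, 2,6-lutidine, CH2Cl2, 0 °C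
Reagents that add atoms: tert-butyldimethylsilyl trifluoromethanesulfonate, CC(C)(C)[Si](C)(C)OS(=O)(=O)C(F)(F)F
Why: Silylation of a hindered secondary alcohol with a silyl triflate and a hindered base; the ether masks the C2 hydroxyl through the metathesis, the basic diazo transfer and the ketene chemistry, where a free hydroxyl would be acylated.

Step 12
Reactants: 18 TBS ether of 17; 19 methyl vinyl ketone
Product: 20 (3E,5R,6R,7S)-6-(benzyloxy)-7-[4-(benzyloxy)phenyl]-7-(TBS-oxy)-5-(EC8)hept-3-en-2-one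
Conditions: 19 (excess), RuCl2(H2IMes)(=CH-C6H4-2-O-i-Pr) (second-generation Hoveyda–Grubbs catalyst, 10 mol %), CH2Cl2, 40 °C
Reagents that add atoms: none
Why: Olefin cross-metathesis of a propenyl group with an electron-poor enone partner, driven by loss of propene and expected to give the E enone; no stereocentre is touched.

Step 13
Reactants: 20 (3E,5R,6R,7S)-6-(benzyloxy)-7-[4-(benzyloxy)phenyl]-7-(TBS-oxy)-5-(EC8)hept-3-en-2-one
Product: 22 (3E,5R,6R,7S)-6-(benzyloxy)-7-[4-(benzyloxy)phenyl]-7-(TBS-oxy)-1-diazo-5-(EC8)hept-3-en-2-one, via trifluoroacetyl diketone 21 (not isolated)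
Conditions: LiN(SiMe3)2, THF, −78 °C; CF3CO2CH2CF3; dilute HCl wash; then MsN3, Et3N, H2O, MeCN, rt
Reagents that add atoms: methanesulfonyl azide, CS(=O)(=O)N=[N+]=[N-]
Why: Detrifluoroacetylative diazo transfer: kinetic deprotonation of the methyl group, trifluoroacetylation to 21, then sulfonyl azide transfer with loss of the trifluoroacetyl group. It reaches the unsaturated diazoketone without exposing a conjugated acid chloride to diazomethane, which would add across the double bond.

Step 14
Reactants: 23 benzyl alcohol; 24 trichloroethylene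
Product: 27 benzyloxyacetylene, via dichlorovinyl ether 25 (not isolated), via lithium benzyloxyacetylide 26 (not isolated)
Conditions: KH, THF, 0 °C; 24, −50 °C → rt; n-BuLi (2.3 equiv), −78 → −40 °C; MeOH, −78 °C; cold pentane work-up, used at once as a cold solution
Reagents that add atoms: none
Why: Ynol ether synthesis from a dichlorovinyl ether: the potassium alkoxide adds to dichloroacetylene formed in the flask from 24, and butyllithium then effects elimination and chlorine–lithium exchange to 26, which is protonated cold. 27 is not stored because benzyl alkynyl ethers rearrange on warming.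

Step 15
Reactants: 22 (3E,5R,6R,7S)-6-(benzyloxy)-7-[4-(benzyloxy)phenyl]-7-(TBS-oxy)-1-diazo-5-(EC8)hept-3-en-2-one; 27 benzyloxyacetylene
Product: 32 5-(benzyloxy)-2-[(1R,2R,3S)-2-(benzyloxy)-3-[4-(benzyloxy)phenyl]-3-(TBS-oxy)-1-(EC8)propyl]phenol, via vinylketene 28 (not isolated), via vinylcyclobutenone 29 (not isolated), via dienylketene 30 (not isolated), via cyclohexadienone 31 (not isolated)
Conditions: 27 (3 equiv), hν (365 nm), ClCH2CH2Cl, 15 °C; evaporation of excess 27; then PhMe, 90 °C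
Reagents that add atoms: none
Why: Irradiation expels N2 and the alkenyl group migrates (Wolff rearrangement) to give vinylketene 28; its carbonyl carbon (future C8a) is attacked by the nucleophilic CH terminus of 27 (future C8) in a [2+2] cycloaddition that also joins C6 to C7 and gives cyclobutenone 29. Heating opens 29 by four-electron conrotatory cleavage to dienylketene 30, which closes ring A by a six-electron disrotatory electrocyclisation between C8a and C4a; tautomerisation of dienone 31 gives phenol 32. This is the diazoketone form of the Danheiser benzannulation of vinylketenes with heteroatom-substituted alkynes. No stereocentre is created, and the sp3 carbons of 29 and 31 are lost on aromatisation. The selectivity needed is the orientation of the cycloaddition; the polarised ynol ether secures it by bonding its oxygen-bearing carbon to the ketene α-carbon, which puts the benzyloxy group meta to the new hydroxyl and para to C4. The E alkene keeps the C4–H bond away from the ketene carbon, so a 1,5-hydrogen shift cannot compete, and it turns the bulky C4 substituent outward in the ring closure. The neutral conditions leave C3, C4, the silyl ether and the benzyl ethers alone. The two-temperature protocol uses up the heat-sensitive ynol ether before warming and delays phenol formation until no ketene is left to acylate it.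

Step 16
Reactants: 32 5-(benzyloxy)-2-[(1R,2R,3S)-2-(benzyloxy)-3-[4-(benzyloxy)phenyl]-3-(TBS-oxy)-1-(EC8)propyl]phenol
Product: 33 5-(benzyloxy)-2-[(1R,2R,3S)-2-(benzyloxy)-3-[4-(benzyloxy)phenyl]-3-hydroxy-1-(EC8)propyl]phenol
Conditions: Bu4NF, AcOH (1:1), THF, 40 °C
Reagents that add atoms: none
Why: Fluoride cleavage of the secondary silyl ether; acetic acid buffering keeps the medium from becoming strongly basic toward the phenol, and no stereocentre is affected.

Step 17
Reactants: 33 5-(benzyloxy)-2-[(1R,2R,3S)-2-(benzyloxy)-3-[4-(benzyloxy)phenyl]-3-hydroxy-1-(EC8)propyl]phenol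
Product: 34 (2R,3R,4R)-3,7-bis(benzyloxy)-2-[4-(benzyloxy)phenyl]-4-(EC8)chromane
Conditions: PPh3, DIAD, PhMe, −20 → 0 °C
Reagents that add atoms: none
Why: Intramolecular Mitsunobu etherification: the C2 alcohol is activated as an alkoxyphosphonium ion and displaced by the neighbouring ring A phenoxide in a 6-exo-tet SN2 closure with inversion. This converts the S carbinol into the 2R centre and gives the 2,3-cis-3,4-trans ring C; a non-polar solvent and low temperature are chosen to disfavour ionisation.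

Step 18
Reactants: 34 (2R,3R,4R)-3,7-bis(benzyloxy)-2-[4-(benzyloxy)phenyl]-4-(EC8)chromane
Product: 35 (2R,3R,4R)-4-[(2R,3R)-2-(3,4-dihydroxyphenyl)-3,5,7-trihydroxychroman-8-yl]-2-(4-hydroxyphenyl)chromane-3,7-diol
Conditions: H2 (1 atm), Pd(OH)2/C, THF/MeOH/H2O, rt
Reagents that add atoms: none
Why: Catalytic hydrogenolysis of all eight benzyl ethers under neutral conditions, stopped as soon as debenzylation is complete so that the benzylic C2–O1 bonds of the two pyran rings are not cleaved; no stereocentre is touched.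

## Compound list

1 | (−)-epicatechin | Oc1cc(O)c2c(c1)O[C@H](c1ccc(O)c(O)c1)[C@H](O)C2 | starting material
2 | 5,7,3',4'-tetra-O-benzyl-(−)-epicatechin | c1c(OCc3ccccc3)cc(OCc3ccccc3)c4c1O[C@H](c2ccc(OCc3ccccc3)c(OCc3ccccc3)c2)[C@H](O)C4 | intermediate
3 | 3,5,7,3',4'-penta-O-benzyl-(−)-epicatechin | c1c(OCc3ccccc3)cc(OCc3ccccc3)c4c1O[C@H](c2ccc(OCc3ccccc3)c(OCc3ccccc3)c2)[C@H](OCc2ccccc2)C4 | intermediate
4 | 8-bromo-3,5,7,3',4'-penta-O-benzyl-(−)-epicatechin | Brc2c(OCc3ccccc3)cc(OCc3ccccc3)c4c2O[C@H](c2ccc(OCc3ccccc3)c(OCc3ccccc3)c2)[C@H](OCc2ccccc2)C4 | intermediate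
5 | (R)-but-3-yn-2-ol | C[C@@H](O)C#C | starting material
6 | (R)-4-(EC8)but-3-yn-2-ol | C[C@@H](O)C#Cc2c(OCc3ccccc3)cc(OCc3ccccc3)c4c2O[C@H](c2ccc(OCc3ccccc3)c(OCc3ccccc3)c2)[C@H](OCc2ccccc2)C4 | intermediate
7 | (R,E)-4-(EC8)but-3-en-2-ol | C[C@@H](O)/C=C/c2c(OCc3ccccc3)cc(OCc3ccccc3)c4c2O[C@H](c2ccc(OCc3ccccc3)c(OCc3ccccc3)c2)[C@H](OCc2ccccc2)C4 | intermediate
8 | 2-(benzyloxy)acetic acid | OC(=O)COCc1ccccc1 | starting material
9 | (R,E)-4-(EC8)but-3-en-2-yl 2-(benzyloxy)acetate | C[C@@H](OC(=O)COCc1ccccc1)/C=C/c2c(OCc3ccccc3)cc(OCc3ccccc3)c4c2O[C@H](c2ccc(OCc3ccccc3)c(OCc3ccccc3)c2)[C@H](OCc2ccccc2)C4 | intermediate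
10 | (Z)-ketene trimethylsilyl acetal of 9, benzyloxy cis to silyloxy | C[C@@H](O/C(O[Si](C)(C)C)=C/OCc1ccccc1)/C=C/c2c(OCc3ccccc3)cc(OCc3ccccc3)c4c2O[C@H](c2ccc(OCc3ccccc3)c(OCc3ccccc3)c2)[C@H](OCc2ccccc2)C4 | intermediate (not isolated)
11 | trimethylsilyl (2R,3R,E)-2-(benzyloxy)-3-(EC8)hex-4-enoate | C[Si](C)(C)OC(=O)[C@H](OCc1ccccc1)[C@@H](c2c(OCc3ccccc3)cc(OCc3ccccc3)c4c2O[C@H](c2ccc(OCc3ccccc3)c(OCc3ccccc3)c2)[C@H](OCc2ccccc2)C4)/C=C/C | intermediate (not isolated)
12 | (2R,3R,E)-2-(benzyloxy)-3-(EC8)hex-4-enoic acid | OC(=O)[C@H](OCc1ccccc1)[C@@H](c2c(OCc3ccccc3)cc(OCc3ccccc3)c4c2O[C@H](c2ccc(OCc3ccccc3)c(OCc3ccccc3)c2)[C@H](OCc2ccccc2)C4)/C=C/C | intermediate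
13 | (2R,3R,E)-2-(benzyloxy)-N-methoxy-N-methyl-3-(EC8)hex-4-enamide | CON(C)C(=O)[C@H](OCc1ccccc1)[C@@H](c2c(OCc3ccccc3)cc(OCc3ccccc3)c4c2O[C@H](c2ccc(OCc3ccccc3)c(OCc3ccccc3)c2)[C@H](OCc2ccccc2)C4)/C=C/C | intermediate
14 | 1-(benzyloxy)-4-bromobenzene | Brc1ccc(OCc2ccccc2)cc1 | starting material
15 | 4-(benzyloxy)phenylmagnesium bromide | Br[Mg]c1ccc(OCc2ccccc2)cc1 | intermediate (not isolated)
16 | (2R,3R,E)-2-(benzyloxy)-1-[4-(benzyloxy)phenyl]-3-(EC8)hex-4-en-1-one | c1ccccc1COc1ccc(cc1)C(=O)[C@H](OCc1ccccc1)[C@@H](c2c(OCc3ccccc3)cc(OCc3ccccc3)c4c2O[C@H](c2ccc(OCc3ccccc3)c(OCc3ccccc3)c2)[C@H](OCc2ccccc2)C4)/C=C/C | intermediate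
17 | (1S,2R,3R,E)-2-(benzyloxy)-1-[4-(benzyloxy)phenyl]-3-(EC8)hex-4-en-1-ol | c1ccccc1COc1ccc(cc1)[C@H](O)[C@H](OCc1ccccc1)[C@@H](c2c(OCc3ccccc3)cc(OCc3ccccc3)c4c2O[C@H](c2ccc(OCc3ccccc3)c(OCc3ccccc3)c2)[C@H](OCc2ccccc2)C4)/C=C/C | intermediate
18 | TBS ether of 17 | c1ccccc1COc1ccc(cc1)[C@H](O[Si](C)(C)C(C)(C)C)[C@H](OCc1ccccc1)[C@@H](c2c(OCc3ccccc3)cc(OCc3ccccc3)c4c2O[C@H](c2ccc(OCc3ccccc3)c(OCc3ccccc3)c2)[C@H](OCc2ccccc2)C4)/C=C/C | intermediate
19 | methyl vinyl ketone (but-3-en-2-one) | CC(=O)C=C | starting material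
20 | (3E,5R,6R,7S)-6-(benzyloxy)-7-[4-(benzyloxy)phenyl]-7-(TBS-oxy)-5-(EC8)hept-3-en-2-one | c1ccccc1COc1ccc(cc1)[C@H](O[Si](C)(C)C(C)(C)C)[C@H](OCc1ccccc1)[C@@H](c2c(OCc3ccccc3)cc(OCc3ccccc3)c4c2O[C@H](c2ccc(OCc3ccccc3)c(OCc3ccccc3)c2)[C@H](OCc2ccccc2)C4)/C=C/C(C)=O | intermediate
21 | (5E,7R,8R,9S)-8-(benzyloxy)-9-[4-(benzyloxy)phenyl]-9-(TBS-oxy)-1,1,1-trifluoro-7-(EC8)non-5-ene-2,4-dione | c1ccccc1COc1ccc(cc1)[C@H](O[Si](C)(C)C(C)(C)C)[C@H](OCc1ccccc1)[C@@H](c2c(OCc3ccccc3)cc(OCc3ccccc3)c4c2O[C@H](c2ccc(OCc3ccccc3)c(OCc3ccccc3)c2)[C@H](OCc2ccccc2)C4)/C=C/C(=O)CC(=O)C(F)(F)F | intermediate (not isolated)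
22 | (3E,5R,6R,7S)-6-(benzyloxy)-7-[4-(benzyloxy)phenyl]-7-(TBS-oxy)-1-diazo-5-(EC8)hept-3-en-2-one | c1ccccc1COc1ccc(cc1)[C@H](O[Si](C)(C)C(C)(C)C)[C@H](OCc1ccccc1)[C@@H](c2c(OCc3ccccc3)cc(OCc3ccccc3)c4c2O[C@H](c2ccc(OCc3ccccc3)c(OCc3ccccc3)c2)[C@H](OCc2ccccc2)C4)/C=C/C(=O)C=[N+]=[N-] | intermediate
23 | benzyl alcohol | OCc1ccccc1 | starting material
24 | trichloroethylene | ClC=C(Cl)Cl | starting material
25 | benzyl (E)-1,2-dichlorovinyl ether | Cl/C=C(/Cl)OCc1ccccc1 | intermediate (not isolated)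
26 | lithium (benzyloxy)acetylide | [Li]C#COCc1ccccc1 | intermediate (not isolated)
27 | benzyloxyacetylene | C#COCc1ccccc1 | intermediate
28 | (3E,5R,6R,7S)-6-(benzyloxy)-7-[4-(benzyloxy)phenyl]-7-(TBS-oxy)-5-(EC8)hepta-1,3-dien-1-one (vinylketene) | c1ccccc1COc1ccc(cc1)[C@H](O[Si](C)(C)C(C)(C)C)[C@H](OCc1ccccc1)[C@@H](c2c(OCc3ccccc3)cc(OCc3ccccc3)c4c2O[C@H](c2ccc(OCc3ccccc3)c(OCc3ccccc3)c2)[C@H](OCc2ccccc2)C4)/C=C/C=C=O | intermediate (not isolated)
29 | 3-(benzyloxy)-4-[(1E,3R,4R,5S)-4-(benzyloxy)-5-[4-(benzyloxy)phenyl]-5-(TBS-oxy)-3-(EC8)pent-1-en-1-yl]cyclobut-2-en-1-one, both epimers at the ring sp3 carbon | c1ccccc1COc1ccc(cc1)[C@H](O[Si](C)(C)C(C)(C)C)[C@H](OCc1ccccc1)[C@@H](c2c(OCc3ccccc3)cc(OCc3ccccc3)c4c2O[C@H](c2ccc(OCc3ccccc3)c(OCc3ccccc3)c2)[C@H](OCc2ccccc2)C4)/C=C/C1C(=O)C=C1OCc1ccccc1 | intermediate (not isolated)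
30 | (3E,5E,7R,8R,9S)-3,8-bis(benzyloxy)-9-[4-(benzyloxy)phenyl]-9-(TBS-oxy)-7-(EC8)nona-1,3,5-trien-1-one (dienylketene) | c1ccccc1COc1ccc(cc1)[C@H](O[Si](C)(C)C(C)(C)C)[C@H](OCc1ccccc1)[C@@H](c2c(OCc3ccccc3)cc(OCc3ccccc3)c4c2O[C@H](c2ccc(OCc3ccccc3)c(OCc3ccccc3)c2)[C@H](OCc2ccccc2)C4)/C=C/C=C(/OCc1ccccc1)C=C=O | intermediate (not isolated)
31 | 3-(benzyloxy)-6-[(1R,2R,3S)-2-(benzyloxy)-3-[4-(benzyloxy)phenyl]-3-(TBS-oxy)-1-(EC8)propyl]cyclohexa-2,4-dien-1-one, both epimers at C6 | c1ccccc1COc1ccc(cc1)[C@H](O[Si](C)(C)C(C)(C)C)[C@H](OCc1ccccc1)[C@@H](c2c(OCc3ccccc3)cc(OCc3ccccc3)c4c2O[C@H](c2ccc(OCc3ccccc3)c(OCc3ccccc3)c2)[C@H](OCc2ccccc2)C4)C1C=CC(OCc2ccccc2)=CC1=O | intermediate (not isolated)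
32 | 5-(benzyloxy)-2-[(1R,2R,3S)-2-(benzyloxy)-3-[4-(benzyloxy)phenyl]-3-(TBS-oxy)-1-(EC8)propyl]phenol | c1ccccc1COc1ccc(cc1)[C@H](O[Si](C)(C)C(C)(C)C)[C@H](OCc1ccccc1)[C@@H](c2c(OCc3ccccc3)cc(OCc3ccccc3)c4c2O[C@H](c2ccc(OCc3ccccc3)c(OCc3ccccc3)c2)[C@H](OCc2ccccc2)C4)c1ccc(OCc2ccccc2)cc1O | intermediate
33 | 5-(benzyloxy)-2-[(1R,2R,3S)-2-(benzyloxy)-3-[4-(benzyloxy)phenyl]-3-hydroxy-1-(EC8)propyl]phenol | c1ccccc1COc1ccc(cc1)[C@H](O)[C@H](OCc1ccccc1)[C@@H](c2c(OCc3ccccc3)cc(OCc3ccccc3)c4c2O[C@H](c2ccc(OCc3ccccc3)c(OCc3ccccc3)c2)[C@H](OCc2ccccc2)C4)c1ccc(OCc2ccccc2)cc1O | intermediate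
34 | (2R,3R,4R)-3,7-bis(benzyloxy)-2-[4-(benzyloxy)phenyl]-4-(EC8)chromane (octa-O-benzyl target) | c1ccccc1COc1ccc(cc1)[C@H]5Oc6cc(OCc7ccccc7)ccc6[C@H](c2c(OCc3ccccc3)cc(OCc3ccccc3)c4c2O[C@H](c2ccc(OCc3ccccc3)c(OCc3ccccc3)c2)[C@H](OCc2ccccc2)C4)[C@H]5OCc1ccccc1 | intermediate
35 | (2R,3R,4R)-4-[(2R,3R)-2-(3,4-dihydroxyphenyl)-3,5,7-trihydroxychroman-8-yl]-2-(4-hydroxyphenyl)chromane-3,7-diol | Oc1ccc([C@H]2Oc3cc(O)ccc3[C@H](c3c(O)cc(O)c4c3O[C@H](c3ccc(O)c(O)c3)[C@H](O)C4)[C@H]2O)cc1 | target

## Step count and least certain steps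

Total: 18 steps. Longest linear sequence: 17 steps (steps 1–13 and 15–18, from 1); step 14 is a one-step side branch.

**Step 15 (key step).** The benzyl ynol ether may rearrange sigmatropically before the cycloaddition has used it. The carbene may leak into cyclopropenation or insertion instead of Wolff migration. Residual ketene may acylate the product phenol. Fallback, setting out from 18: the same vinylketene is generated thermally, without light. Cross-metathesis of 18 with but-3-enoic acid (same ruthenium catalyst) would give the β,γ-unsaturated acid (3E,5R,6R,7S)-6-(benzyloxy)-7-[4-(benzyloxy)phenyl]-7-(TBS-oxy)-5-(EC8)hept-3-enoic acid F1. Oxalyl chloride converts it into the acid chloride F2. Et3N with 27 in CH2Cl2 at 0–20 °C dehydrochlorinates F2 to 28, which is trapped as 29. After filtration and evaporation, heating in toluene returns to the route at 32.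

**Step 12.** Formation of the ruthenium alkylidene at the propenyl group may be slow, because the allylic carbon carries the 2,6-disubstituted ring D and a branched chain; the catalyst may then decompose first. Fallback, setting out from 18: oxidative cleavage (OsO4 cat., NaIO4, 2,6-lutidine, dioxane/H2O) gives the aldehyde (2R,3R,4S)-3-(benzyloxy)-4-[4-(benzyloxy)phenyl]-4-(TBS-oxy)-2-(EC8)butanal F3. It is used at once to limit epimerisation at the α-aryl carbon. Wittig olefination with 1-(triphenylphosphoranylidene)propan-2-one in toluene at 60 °C returns to the route at 20.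

**Step 17.** The alkoxyphosphonium ion sits on a 4-benzyloxybenzylic carbon and may ionise before the phenoxide displaces it. That would erode the inversion and favour the all-equatorial 2,3-trans isomer. Fallback, setting out from 13: the donor that drives ionisation is removed.
- 13 is treated with 4-(tosyloxy)phenylmagnesium chloride F4 (from 4-bromophenyl 4-methylbenzenesulfonate and i-PrMgCl·LiCl) to give the 4-(tosyloxy)phenyl ketone F5.
- The operations of steps 10 to 16 then lead through the anti alcohol F6, its silyl ether F7, the methyl enone F8, the diazoketone F9, the ring A phenol F10 and the phenol–alcohol F11.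
- With a sulfonyloxy group in place of the benzyloxy group, the Mitsunobu closure to the 4'-O-tosyl flavan F12 should be a clean SN2 process.
- KOH in MeOH/THF at 60 °C frees the 4'-phenol F13, and hydrogenolysis as in step 18 returns to the route at 35, at the cost of one extra step.

**Step 4.** Oxidative addition into the di-ortho-oxygenated, electron-rich C8–Br bond may be sluggish, and the base may isomerise the aryl propargylic alcohol to an enone. Fallback, setting out from 4:
- Bromine–lithium exchange (n-BuLi, THF, −78 °C) and DMF give the aldehyde 8-formyl-3,5,7,3',4'-penta-O-benzyl-(−)-epicatechin F14.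
- Wittig olefination with 1-(triphenylphosphoranylidene)propan-2-one gives the enone (E)-4-(EC8)but-3-en-2-one F15.
- Reduction with catecholborane and (S)-2-methyl-CBS-oxazaborolidine, which treats the alkenyl group as the large substituent, returns to the route at 7.

## Further compounds

F1 | step 15 | (3E,5R,6R,7S)-6-(benzyloxy)-7-[4-(benzyloxy)phenyl]-7-(TBS-oxy)-5-(EC8)hept-3-enoic acid | c1ccccc1COc1ccc(cc1)[C@H](O[Si](C)(C)C(C)(C)C)[C@H](OCc1ccccc1)[C@@H](c2c(OCc3ccccc3)cc(OCc3ccccc3)c4c2O[C@H](c2ccc(OCc3ccccc3)c(OCc3ccccc3)c2)[C@H](OCc2ccccc2)C4)/C=C/CC(=O)O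
F2 | step 15 | (3E,5R,6R,7S)-6-(benzyloxy)-7-[4-(benzyloxy)phenyl]-7-(TBS-oxy)-5-(EC8)hept-3-enoyl chloride | c1ccccc1COc1ccc(cc1)[C@H](O[Si](C)(C)C(C)(C)C)[C@H](OCc1ccccc1)[C@@H](c2c(OCc3ccccc3)cc(OCc3ccccc3)c4c2O[C@H](c2ccc(OCc3ccccc3)c(OCc3ccccc3)c2)[C@H](OCc2ccccc2)C4)/C=C/CC(=O)Cl
F3 | step 12 | (2R,3R,4S)-3-(benzyloxy)-4-[4-(benzyloxy)phenyl]-4-(TBS-oxy)-2-(EC8)butanal | c1ccccc1COc1ccc(cc1)[C@H](O[Si](C)(C)C(C)(C)C)[C@H](OCc1ccccc1)[C@@H](c2c(OCc3ccccc3)cc(OCc3ccccc3)c4c2O[C@H](c2ccc(OCc3ccccc3)c(OCc3ccccc3)c2)[C@H](OCc2ccccc2)C4)C=O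
F4 | step 17 | 4-(tosyloxy)phenylmagnesium chloride | Cc1ccc(cc1)S(=O)(=O)Oc1ccc([Mg]Cl)cc1
F5 | step 17 | (2R,3R,E)-2-(benzyloxy)-3-(EC8)-1-[4-(tosyloxy)phenyl]hex-4-en-1-one | Cc1ccc(cc1)S(=O)(=O)Oc1ccc(cc1)C(=O)[C@H](OCc1ccccc1)[C@@H](c2c(OCc3ccccc3)cc(OCc3ccccc3)c4c2O[C@H](c2ccc(OCc3ccccc3)c(OCc3ccccc3)c2)[C@H](OCc2ccccc2)C4)/C=C/C
F6 | step 17 | (1S,2R,3R,E)-2-(benzyloxy)-3-(EC8)-1-[4-(tosyloxy)phenyl]hex-4-en-1-ol | Cc1ccc(cc1)S(=O)(=O)Oc1ccc(cc1)[C@H](O)[C@H](OCc1ccccc1)[C@@H](c2c(OCc3ccccc3)cc(OCc3ccccc3)c4c2O[C@H](c2ccc(OCc3ccccc3)c(OCc3ccccc3)c2)[C@H](OCc2ccccc2)C4)/C=C/C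
F7 | step 17 | TBS ether of F6 | Cc1ccc(cc1)S(=O)(=O)Oc1ccc(cc1)[C@H](O[Si](C)(C)C(C)(C)C)[C@H](OCc1ccccc1)[C@@H](c2c(OCc3ccccc3)cc(OCc3ccccc3)c4c2O[C@H](c2ccc(OCc3ccccc3)c(OCc3ccccc3)c2)[C@H](OCc2ccccc2)C4)/C=C/C
F8 | step 17 | (3E,5R,6R,7S)-6-(benzyloxy)-7-(TBS-oxy)-5-(EC8)-7-[4-(tosyloxy)phenyl]hept-3-en-2-one | Cc1ccc(cc1)S(=O)(=O)Oc1ccc(cc1)[C@H](O[Si](C)(C)C(C)(C)C)[C@H](OCc1ccccc1)[C@@H](c2c(OCc3ccccc3)cc(OCc3ccccc3)c4c2O[C@H](c2ccc(OCc3ccccc3)c(OCc3ccccc3)c2)[C@H](OCc2ccccc2)C4)/C=C/C(C)=O
F9 | step 17 | (3E,5R,6R,7S)-6-(benzyloxy)-7-(TBS-oxy)-1-diazo-5-(EC8)-7-[4-(tosyloxy)phenyl]hept-3-en-2-one | Cc1ccc(cc1)S(=O)(=O)Oc1ccc(cc1)[C@H](O[Si](C)(C)C(C)(C)C)[C@H](OCc1ccccc1)[C@@H](c2c(OCc3ccccc3)cc(OCc3ccccc3)c4c2O[C@H](c2ccc(OCc3ccccc3)c(OCc3ccccc3)c2)[C@H](OCc2ccccc2)C4)/C=C/C(=O)C=[N+]=[N-]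
F10 | step 17 | 5-(benzyloxy)-2-[(1R,2R,3S)-2-(benzyloxy)-3-(TBS-oxy)-1-(EC8)-3-[4-(tosyloxy)phenyl]propyl]phenol | Cc1ccc(cc1)S(=O)(=O)Oc1ccc(cc1)[C@H](O[Si](C)(C)C(C)(C)C)[C@H](OCc1ccccc1)[C@@H](c2c(OCc3ccccc3)cc(OCc3ccccc3)c4c2O[C@H](c2ccc(OCc3ccccc3)c(OCc3ccccc3)c2)[C@H](OCc2ccccc2)C4)c1ccc(OCc2ccccc2)cc1O
F11 | step 17 | 5-(benzyloxy)-2-[(1R,2R,3S)-2-(benzyloxy)-3-hydroxy-1-(EC8)-3-[4-(tosyloxy)phenyl]propyl]phenol | Cc1ccc(cc1)S(=O)(=O)Oc1ccc(cc1)[C@H](O)[C@H](OCc1ccccc1)[C@@H](c2c(OCc3ccccc3)cc(OCc3ccccc3)c4c2O[C@H](c2ccc(OCc3ccccc3)c(OCc3ccccc3)c2)[C@H](OCc2ccccc2)C4)c1ccc(OCc2ccccc2)cc1O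
F12 | step 17 | 4-[(2R,3R,4R)-3,7-bis(benzyloxy)-4-(EC8)chroman-2-yl]phenyl 4-methylbenzenesulfonate | Cc1ccc(cc1)S(=O)(=O)Oc1ccc(cc1)[C@H]5Oc6cc(OCc7ccccc7)ccc6[C@H](c2c(OCc3ccccc3)cc(OCc3ccccc3)c4c2O[C@H](c2ccc(OCc3ccccc3)c(OCc3ccccc3)c2)[C@H](OCc2ccccc2)C4)[C@H]5OCc1ccccc1
F13 | step 17 | 4-[(2R,3R,4R)-3,7-bis(benzyloxy)-4-(EC8)chroman-2-yl]phenol | Oc1ccc(cc1)[C@H]5Oc6cc(OCc7ccccc7)ccc6[C@H](c2c(OCc3ccccc3)cc(OCc3ccccc3)c4c2O[C@H](c2ccc(OCc3ccccc3)c(OCc3ccccc3)c2)[C@H](OCc2ccccc2)C4)[C@H]5OCc1ccccc1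
F14 | step 4 | 8-formyl-3,5,7,3',4'-penta-O-benzyl-(−)-epicatechin | O=Cc2c(OCc3ccccc3)cc(OCc3ccccc3)c4c2O[C@H](c2ccc(OCc3ccccc3)c(OCc3ccccc3)c2)[C@H](OCc2ccccc2)C4
F15 | step 4 | (E)-4-(EC8)but-3-en-2-one | CC(=O)/C=C/c2c(OCc3ccccc3)cc(OCc3ccccc3)c4c2O[C@H](c2ccc(OCc3ccccc3)c(OCc3ccccc3)c2)[C@H](OCc2ccccc2)C4
A1 | alternative 1 | 4-(benzyloxy)-3-[(E)-3-(3,4-bis(benzyloxy)phenyl)allyl]-6-{[(2R,3R,4S)-3,7-bis(benzyloxy)-2-(4-(benzyloxy)phenyl)chroman-4-yl]methyl}-2H-pyran-2-one | c1ccccc1COc1ccc(cc1)[C@H]5Oc6cc(OCc7ccccc7)ccc6[C@H](Cc6cc(OCc7ccccc7)c(C/C=C/c7ccc(OCc8ccccc8)c(OCc8ccccc8)c7)c(=O)o6)[C@H]5OCc1ccccc1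
A2 | alternative 1 | 2-[(2R,3R,4R)-3,7-bis(benzyloxy)-2-(4-(benzyloxy)phenyl)chroman-4-yl]-5-(benzyloxy)-4-[(E)-3-(3,4-bis(benzyloxy)phenyl)allyl]benzene-1,3-diol | c1ccccc1COc1ccc(cc1)[C@H]5Oc6cc(OCc7ccccc7)ccc6[C@H](c6c(O)c(C/C=C/c7ccc(OCc8ccccc8)c(OCc8ccccc8)c7)c(OCc7ccccc7)cc6O)[C@H]5OCc1ccccc1
A3 | alternative 2 | 1-[4-(benzyloxy)phenyl]-1-[3-(benzyloxy)phenoxy]-3-(EC8)propane-2,3-diyl diacetate; C1 and C2 configured as C2 and C3 of the target, C3 either epimer | c1ccccc1COc1ccc(cc1)[C@@H](Oc1cccc(OCc2ccccc2)c1)[C@H](OC(C)=O)C(OC(C)=O)c2c(OCc3ccccc3)cc(OCc3ccccc3)c4c2O[C@H](c2ccc(OCc3ccccc3)c(OCc3ccccc3)c2)[C@H](OCc2ccccc2)C4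
A4 | alternative 2 | (2R,3R,4R)-7-(benzyloxy)-2-[4-(benzyloxy)phenyl]-4-(EC8)chroman-3-yl acetate | c1ccccc1COc1ccc(cc1)[C@H]5Oc6cc(OCc7ccccc7)ccc6[C@H](c2c(OCc3ccccc3)cc(OCc3ccccc3)c4c2O[C@H](c2ccc(OCc3ccccc3)c(OCc3ccccc3)c2)[C@H](OCc2ccccc2)C4)[C@H]5OC(C)=O
A5 | alternative 3 | tert-butyl{5-(benzyloxy)-2-[(R)-{(2R,3S)-3-[4-(benzyloxy)phenyl]oxiran-2-yl}(EC8)methyl]phenoxy}dimethylsilane (cis-epoxide) | c1ccccc1COc1ccc(cc1)[C@@H]1O[C@@H]1[C@@H](c2c(OCc3ccccc3)cc(OCc3ccccc3)c4c2O[C@H](c2ccc(OCc3ccccc3)c(OCc3ccccc3)c2)[C@H](OCc2ccccc2)C4)c1ccc(OCc2ccccc2)cc1O[Si](C)(C)C(C)(C)C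
A6 | alternative 3 | (2R,3R,4R)-7-(benzyloxy)-2-[4-(benzyloxy)phenyl]-4-(EC8)chroman-3-ol | c1ccccc1COc1ccc(cc1)[C@H]5Oc6cc(OCc7ccccc7)ccc6[C@H](c2c(OCc3ccccc3)cc(OCc3ccccc3)c4c2O[C@H](c2ccc(OCc3ccccc3)c(OCc3ccccc3)c2)[C@H](OCc2ccccc2)C4)[C@H]5O
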